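**Strategy.** Everything rests on disconnecting the N–CH2–CH unit of the piperidine: one C–C bond between an N-bound methylene and the cycloheptene carbon adjacent to the hydroxymethyl-bearing quaternary carbon. The other six rings are built first on a cis-fused cyclopentane δ-lactone, obtained by desymmetrising a 2-ethynyl-2-propanoate cyclopentane-1,3-dione; spiro-pyrrolidine γ-lactone, cyclopentene and cycloheptene follow. In the key step a photo-oxidised N–CH2SiMe3 group gives an α-amino radical that closes 6-exo onto the cycloheptene, completing the 2-azabicyclo[3.2.1]octane and the last stereocentre. It exploits the 1,3-syn placement, across the cyclopentane, of the spiro-carbon nitrogen and the alkene carbon. The precursor is the hexacyclic N-(trimethylsilylmethyl) amine.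

Key step: step 21

Remark: the catalyst enantiomers in steps 3, 14 and 17 are those the usual models predict for the configurations drawn; the antipodal catalyst would be taken if the sense proved reversed.

Step 1
Reactants: 1 cyclopentane-1,3-dione; 2 methyl acrylate
Product: 3 methyl 3-(2,5-dioxocyclopentyl)propanoate
Conditions: Et3N (0.2 equiv), MeCN, 60 °C
Reagents that add atoms: methyl acrylate (2), C=CC(=O)OC
Why: Michael addition of the acidic cyclic 1,3-dione at C-2 to the acrylate should stop at the mono-adduct with one equivalent of acceptor; no stereocentre is formed.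

Step 2
Reactants: 3 methyl 3-(2,5-dioxocyclopentyl)propanoate; 4 1-[(trimethylsilyl)ethynyl]-1,2-benziodoxol-3(1H)-one (TMS-EBX)
Product: 5 methyl 3-(1-ethynyl-2,5-dioxocyclopentyl)propanoate
Conditions: Bu4NF (1.3 equiv), THF, −78 °C to rt
Reagents that add atoms: TMS-EBX (4), C[Si](C)(C)C#CI1OC(=O)c2ccccc12
Why: Fluoride unmasks the ethynyl benziodoxolone and the dione enolate is C-alkynylated (electrophilic alkynylation with a hypervalent iodine reagent), giving a quaternary but still prochiral carbon.

Step 3
Reactants: 5 methyl 3-(1-ethynyl-2,5-dioxocyclopentyl)propanoate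
Product: 7 cis-fused keto δ-lactone (4aS,7aR)-4a-ethynylhexahydrocyclopenta[b]pyran-2,5-dione, via hydroxy ketone 6 (not isolated)
Conditions: (S)-2-methyl-CBS-oxazaborolidine (20 mol %), catecholborane (1.1 equiv), toluene, −78 °C; then TsOH·H2O (cat.), toluene, 50 °C
Reagents that add atoms: none
Why: Corey–Bakshi–Shibata reduction desymmetrises the dione: the catalyst fixes the carbinol as R, hydride arrives syn to the slim ethynyl group so that OH is cis to the propanoate chain, and this cis hydroxy ester lactonises, which sets both stereocentres of the bicycle.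

Step 4
Reactants: 7 cis-fused keto δ-lactone
Product: 8 (4aS,7aR)-4a-ethynyl-3,4,4a,7a-tetrahydrocyclopenta[b]pyran-2,5-dione (cyclopentenone)
Conditions: IBX (2.5 equiv), DMSO–fluorobenzene, 70 °C
Reagents that add atoms: none
Why: IBX dehydrogenation of the ketone can only go toward its single α-CH2 (the other α-carbon is quaternary) and leaves both stereocentres untouched.

Step 5
Reactants: 8 cyclopentenone; 9 tributyl[(methoxymethoxy)methyl]stannane
Product: 10 tertiary allylic alcohol (1,2-adduct of 8 carrying OH and CH2OCH2OCH3 on the former carbonyl carbon)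
Conditions: 9 (2.4 equiv), n-BuLi (2.3 equiv), THF, −78 °C; then 8, −78 °C; aq. NH4Cl
Reagents that add atoms: tributyl[(methoxymethoxy)methyl]stannane (9), CCCC[Sn](CCCC)(CCCC)COCOC
Why: Tin–lithium exchange gives (methoxymethoxy)methyllithium, which after sacrificial deprotonation of the alkyne adds 1,2 to the enone carbonyl faster than to the lactone at −78 °C; the new carbinol centre (drawn from convex-face attack) is erased in step 6.

Step 6
Reactants: 10 tertiary allylic alcohol
Product: 11 transposed enone (ring ketone next to the lactone CH–O; CH2OCH2OCH3 on the β-carbon beside the ethynyl-bearing carbon)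
Conditions: pyridinium chlorochromate C5H5NH[CrO3Cl] (2 equiv), 4 Å MS, CH2Cl2, rt
Reagents that add atoms: none
Why: Babler–Dauben oxidative 1,3-transposition (allylic [3,3] shift of the chromate ester, then oxidation) moves the oxygen to the far allylic carbon; no stereocentre is created.

Step 7
Reactants: 11 transposed enone
Product: 13 β-vinyl ketone with vicinal quaternary carbons (vinyl cis to ethynyl, CH2OCH2OCH3 cis to the lactone CH2), via trimethylsilyl enol ether 12 (not isolated)
Conditions: CH2=CHMgBr (4 equiv), CuBr·SMe2 (0.3 equiv), Me3SiCl, THF, −78 to −30 °C; then 1 M HCl, THF, 0 °C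
Reagents that add atoms: vinylmagnesium bromide, C=C[Mg]Br
Why: Copper-catalysed, silyl-accelerated conjugate addition forms the second quaternary carbon; vinyl should enter on the convex face, syn to the rod-like ethynyl and anti to the lactone CH2 on the neighbouring quaternary carbon.

Step 8
Reactants: 13 β-vinyl ketone
Product: 14 trichloromethyl carbinol (CCl3 on the vinyl/ethynyl face, OH on the lactone-oxygen face)
Conditions: Cl3CCO2H, Cl3CCO2Na, DMF, 0 °C to rt
Reagents that add atoms: trichloroacetic acid, OC(=O)C(Cl)(Cl)Cl
Why: Decarboxylatively generated trichloromethyl anion adds to the ketone (first half of the Corey–Link sequence) anti to the α-acyloxy substituent (Felkin–Anh), i.e. on the vinyl/ethynyl face.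

Step 9
Reactants: 14 trichloromethyl carbinol
Product: 17 α-azido acid (azide on the vinyl/ethynyl face, CO2H cis to the lactone oxygen), via gem-dichloroepoxide 15 (not isolated), via azido acyl chloride 16 (not isolated)
Conditions: NaN3 (3 equiv), DBU (3 equiv), 18-crown-6 (cat.), DME–H2O (20:1), rt; then aq. KHSO4
Reagents that add atoms: sodium azide, [Na+].[N-]=[N+]=[N-]; water, O
Why: Corey–Link reaction: the alkoxide closes to the dichloroepoxide, azide opens it at the fully substituted carbon with inversion (nitrogen ends on the vinyl face, the carboxyl carbon on the lactone face), and the acyl chloride is hydrolysed.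

Step 10
Reactants: 17 α-azido acid
Product: 19 azido alcohol (CH2OH in place of CO2H), via isobutyl mixed anhydride 18 (not isolated)
Conditions: i-BuOCOCl, N-methylmorpholine, THF, −15 °C; then NaBH4, H2O, 0 °C
Reagents that add atoms: none
Why: The free acid alone is activated as its mixed carbonic anhydride and reduced by NaBH4, to which lactone, azide and alkyne are inert at 0 °C.

Step 11
Reactants: 19 azido alcohol; 20 (trimethylsilyl)methyl trifluoromethanesulfonate
Product: 22 N-(trimethylsilylmethyl) amino alcohol, via primary amine 21 (not isolated)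
Conditions: PMe3, THF–H2O, 40 °C; evaporate; then 20 (1.05 equiv), i-Pr2NEt, CH2Cl2, −20 °C to rt
Reagents that add atoms: (trimethylsilyl)methyl trifluoromethanesulfonate (20), C[Si](C)(C)COS(=O)(=O)C(F)(F)F
Why: Staudinger reduction of the tertiary azide (retention) is followed by N-monoalkylation with the α-silyl triflate, the amine being more nucleophilic than the neopentyl hydroxyl.

Step 12
Reactants: 22 N-(trimethylsilylmethyl) amino alcohol; 23 methyl (2E)-4-bromo-3-methylbut-2-enoate
Product: 24 tertiary amine carrying N–CH2SiMe3 and N–CH2C(CH3)=CHCO2CH3 (E)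
Conditions: K2CO3, NaI (cat.), MeCN, 60 °C
Reagents that add atoms: methyl (2E)-4-bromo-3-methylbut-2-enoate (23), COC(=O)/C=C(C)/CBr
Why: SN2 N-alkylation by the reactive allylic bromide should overcome the hindrance of the secondary amine and keeps the E-enoate geometry.

Step 13
Reactants: 24 tertiary amine
Product: 25 α-amino aldehyde (CHO in place of CH2OH)
Conditions: SO3·pyridine, DMSO, i-Pr2NEt, CH2Cl2, 0 °C
Reagents that add atoms: none
Why: Parikh–Doering oxidation converts the primary alcohol into a non-enolisable aldehyde and tolerates the tertiary amine.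

Step 14
Reactants: 25 α-amino aldehyde
Product: 26 spiro pyrrolidin-3-one with quaternary C(CH3)(CH2CO2CH3) (methyl cis to the cyclopentane CH2)
Conditions: chiral aminoindanol-derived N-pentafluorophenyl triazolium tetrafluoroborate (20 mol %, matched enantiomer), KN(SiMe3)2 (20 mol %), toluene, rt
Reagents that add atoms: none
Why: Intramolecular Stetter reaction: the carbene-derived acyl anion adds 5-exo to the β-carbon of the E-enoate, closing the pyrrolidinone and forming the quaternary carbon, whose configuration is set by the chiral carbene's choice of enoate face.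

Step 15
Reactants: 26 spiro pyrrolidin-3-one
Product: 28 spiro pyrrolidine cis-fused to the γ-lactone, via hydroxy ester 27 (not isolated)
Conditions: NaBH4, MeOH, −40 °C; then TsOH·H2O (1.5 equiv), toluene, 60 °C; aq. NaHCO3
Reagents that add atoms: none
Why: Hydride attacks the ketone from the face of the methyl group and the cyclopentane CH2 (the other face carries the acetate arm and the oxygenated ring carbon), so OH is cis to the acetate arm and lactonises to the cis-fused γ-lactone.

Step 16
Reactants: 28 spiro pyrrolidine γ-lactone (terminal alkyne)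
Product: 29 2-substituted cyclopent-2-enone
Conditions: Co2(CO)8 (1.1 equiv), ethylene (40 bar), DMSO (5 equiv), toluene, 70 °C; then air, 1 M HCl wash
Reagents that add atoms: ethylene, C=C; carbon monoxide (from Co2(CO)8), [C-]#[O+]
Why: Intermolecular Pauson–Khand reaction places the substituted alkyne carbon α to the new carbonyl; no stereocentre is formed.

Step 17
Reactants: 29 cyclopentenone
Product: 30 (R)-cyclopent-2-enol
Conditions: (S)-2-methyl-CBS-oxazaborolidine (0.5 equiv), catecholborane, toluene, −78 °C
Reagents that add atoms: none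
Why: Corey–Bakshi–Shibata 1,2-reduction of the α-substituted enone is catalyst-controlled (alkene carbon as the large group) and gives the R carbinol.

Step 18
Reactants: 30 cyclopentenol
Product: 32 aldehyde (trisubstituted cyclopentene with CH2CHO on the allylic ring carbon), via allyl vinyl ether 31 (not isolated)
Conditions: ethyl vinyl ether, Hg(OAc)2 (0.3 equiv), reflux; evaporate; toluene, 180 °C (sealed tube)
Reagents that add atoms: ethyl vinyl ether, C=COCC
Why: Claisen rearrangement transfers the carbinol configuration suprafacially to the new C–C stereocentre (CH2CHO on the face that carried oxygen) and moves the alkene to its final trisubstituted position.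

Step 19
Reactants: 32 aldehyde
Product: 33 diene (allyl group in place of CH2CHO)
Conditions: Ph3PCH3Br, KN(SiMe3)2, THF, 0 °C; then 32, −78 to 0 °C
Reagents that add atoms: methyltriphenylphosphonium bromide, C[P+](c1ccccc1)(c1ccccc1)c1ccccc1.[Br-]
Why: Wittig methylenation of the aldehyde, faster than ylide attack on the lactones at low temperature.

Step 20
Reactants: 33 diene
Product: 34 hexacyclic cycloheptene N-(trimethylsilylmethyl) amine
Conditions: second-generation Grubbs catalyst (H2IMes)(PCy3)Cl2Ru=CHPh (10 mol %), TsOH·H2O (1.05 equiv), CH2Cl2, 40 °C; aq. NaHCO3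
Reagents that add atoms: none
Why: Ring-closing metathesis joins the allyl group and the vinyl group (both on the same face of the cyclopentane) into the cis-fused cycloheptene; the amine is protonated to spare the catalyst and the trisubstituted cyclopentene does not take part.

Step 21
Reactants: 34 hexacyclic cycloheptene N-(trimethylsilylmethyl) amine
Product: 35 O-methoxymethyl ether of the target
Conditions: 1,4-dicyanonaphthalene (0.3 equiv), hν (450 W Hg lamp, Pyrex), i-PrOH, rt
Reagents that add atoms: none
Why: Excited 1,4-dicyanonaphthalene oxidises the tertiary amine to its radical cation, i-PrOH-assisted loss of Me3Si+ gives the N–CH2 radical only at the exocyclic methylene, this adds to the nearer carbon of the cycloheptene, and the resulting secondary radical is reduced by the sensitiser radical anion and protonated by i-PrOH. The closest known reaction type is the photoinduced-electron-transfer cyclisation of α-(trimethylsilyl)methyl amines onto unactivated alkenes to 1-azabicycles. The piperidine closes in the 6-exo-trig mode through the one new C–C bond, which also completes the 2-azabicyclo[3.2.1]octane with the cyclopentane. The new CH stereocentre is controlled by the tether: the radical, held on nitrogen above the spiro carbon, reaches only the alkene face syn to the cyclopentane CH2, and the epimer would need a trans-bridged boat. The step needs 6-exo rather than 7-endo attack and cyclisation faster than hydrogen capture, which the 1,3-syn placement of nitrogen and the alkene carbon on the rigid cyclopentane should secure; the trisubstituted cyclopentene is out of reach and the lactones and acetal are inert.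

Step 22
Reactants: 35 O-methoxymethyl ether of the target
Product: 36 target CNP0247797.1
Conditions: 3 M aq. HCl, THF, 45 °C; then aq. NaHCO3
Reagents that add atoms: none
Why: Acid hydrolysis of the methoxymethyl acetal frees the primary alcohol, while both lactones, the protonated amine and the alkene are stable.

**Compound list**

1 | cyclopentane-1,3-dione | O=C1CCC(=O)C1 | starting material
2 | methyl acrylate | C=CC(=O)OC | starting material
3 | methyl 3-(2,5-dioxocyclopentyl)propanoate | COC(=O)CCC1C(=O)CCC1=O | intermediate
4 | 1-[(trimethylsilyl)ethynyl]-1,2-benziodoxol-3(1H)-one (TMS-EBX) | C[Si](C)(C)C#CI1OC(=O)c2ccccc12 | starting material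
5 | methyl 3-(1-ethynyl-2,5-dioxocyclopentyl)propanoate | COC(=O)CCC1(C#C)C(=O)CCC1=O | intermediate
6 | methyl 3-[(1S,2R)-1-ethynyl-2-hydroxy-5-oxocyclopentyl]propanoate (OH cis to the propanoate chain) | COC(=O)CC[C@@]1(C#C)C(=O)CC[C@H]1O | intermediate
7 | (4aS,7aR)-4a-ethynylhexahydrocyclopenta[b]pyran-2,5-dione (cis-fused keto δ-lactone) | O=C1CC[C@@]2(C#C)C(=O)CC[C@H]2O1 | intermediate
8 | (4aS,7aR)-4a-ethynyl-3,4,4a,7a-tetrahydrocyclopenta[b]pyran-2,5-dione (cyclopentenone) | O=C1CC[C@@]2(C#C)C(=O)C=C[C@H]2O1 | intermediate
9 | tributyl[(methoxymethoxy)methyl]stannane | CCCC[Sn](CCCC)(CCCC)COCOC | starting material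
10 | tertiary allylic alcohol, 1,2-adduct of 8 (OH and CH2OCH2OCH3 on the former carbonyl carbon, the latter on the ethynyl face) | O=C1CC[C@@]2(C#C)[C@](O)(COCOC)C=C[C@H]2O1 | intermediate
11 | transposed enone (ketone beside the lactone CH–O; CH2OCH2OCH3 on the alkene carbon beside the ethynyl carbon) | O=C1CC[C@@]2(C#C)C(COCOC)=CC(=O)[C@H]2O1 | intermediate
12 | trimethylsilyl enol ether of 13 | O=C1CC[C@@]2(C#C)[C@@](C=C)(COCOC)C=C(O[Si](C)(C)C)[C@H]2O1 | intermediate
13 | β-vinyl ketone (vinyl cis to ethynyl; CH2OCH2OCH3 cis to the lactone CH2) | O=C1CC[C@@]2(C#C)[C@@](C=C)(COCOC)CC(=O)[C@H]2O1 | intermediate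
14 | trichloromethyl carbinol (CCl3 on the vinyl/ethynyl face) | O=C1CC[C@@]2(C#C)[C@@](C=C)(COCOC)C[C@](O)(C(Cl)(Cl)Cl)[C@H]2O1 | intermediate
15 | spiro gem-dichloroepoxide | O=C1CC[C@@]2(C#C)[C@@](C=C)(COCOC)C[C@@]3(OC3(Cl)Cl)[C@H]2O1 | intermediate
16 | α-azido acyl chloride | O=C1CC[C@@]2(C#C)[C@@](C=C)(COCOC)C[C@@](N=[N+]=[N-])(C(=O)Cl)[C@H]2O1 | intermediate
17 | α-azido acid (azide on the vinyl/ethynyl face, CO2H cis to the lactone oxygen) | O=C1CC[C@@]2(C#C)[C@@](C=C)(COCOC)C[C@@](N=[N+]=[N-])(C(=O)O)[C@H]2O1 | intermediate
18 | isobutyl carbonic mixed anhydride of 17 | O=C1CC[C@@]2(C#C)[C@@](C=C)(COCOC)C[C@@](N=[N+]=[N-])(C(=O)OC(=O)OCC(C)C)[C@H]2O1 | intermediate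
19 | azido alcohol | O=C1CC[C@@]2(C#C)[C@@](C=C)(COCOC)C[C@@](N=[N+]=[N-])(CO)[C@H]2O1 | intermediate
20 | (trimethylsilyl)methyl trifluoromethanesulfonate | C[Si](C)(C)COS(=O)(=O)C(F)(F)F | starting material
21 | primary amino alcohol | O=C1CC[C@@]2(C#C)[C@@](C=C)(COCOC)C[C@@](N)(CO)[C@H]2O1 | intermediate
22 | N-(trimethylsilylmethyl) amino alcohol | O=C1CC[C@@]2(C#C)[C@@](C=C)(COCOC)C[C@@](NC[Si](C)(C)C)(CO)[C@H]2O1 | intermediate
23 | methyl (2E)-4-bromo-3-methylbut-2-enoate | COC(=O)/C=C(C)/CBr | starting material
24 | tertiary amine with N–CH2SiMe3 and N–CH2C(CH3)=CHCO2CH3 (E) | O=C1CC[C@@]2(C#C)[C@@](C=C)(COCOC)C[C@@](N(C[Si](C)(C)C)C/C(C)=C/C(=O)OC)(CO)[C@H]2O1 | intermediate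
25 | α-amino aldehyde | O=C1CC[C@@]2(C#C)[C@@](C=C)(COCOC)C[C@@](N(C[Si](C)(C)C)C/C(C)=C/C(=O)OC)(C=O)[C@H]2O1 | intermediate
26 | spiro pyrrolidin-3-one with quaternary C(CH3)(CH2CO2CH3) (methyl cis to the cyclopentane CH2) | O=C1CC[C@@]2(C#C)[C@@](C=C)(COCOC)C[C@]3(N(C[Si](C)(C)C)C[C@](C)(CC(=O)OC)C3=O)[C@H]2O1 | intermediate
27 | hydroxy ester (OH cis to the CH2CO2CH3 arm) | O=C1CC[C@@]2(C#C)[C@@](C=C)(COCOC)C[C@]3(N(C[Si](C)(C)C)C[C@](C)(CC(=O)OC)[C@@H]3O)[C@H]2O1 | intermediate
28 | spiro pyrrolidine cis-fused to the γ-lactone (alkyne, vinyl, CH2OCH2OCH3 and N–CH2SiMe3 retained) | O=C1CC[C@@]2(C#C)[C@@](C=C)(COCOC)C[C@]3(N(C[Si](C)(C)C)C[C@]4(C)CC(=O)O[C@H]34)[C@H]2O1 | intermediate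
29 | 2-substituted cyclopent-2-enone | O=C1CC[C@@]2(C5=CCCC5=O)[C@@](C=C)(COCOC)C[C@]3(N(C[Si](C)(C)C)C[C@]4(C)CC(=O)O[C@H]34)[C@H]2O1 | intermediate
30 | (R)-cyclopent-2-enol | O=C1CC[C@@]2(C5=CCC[C@H]5O)[C@@](C=C)(COCOC)C[C@]3(N(C[Si](C)(C)C)C[C@]4(C)CC(=O)O[C@H]34)[C@H]2O1 | intermediate
31 | allyl vinyl ether of 30 | O=C1CC[C@@]2(C5=CCC[C@H]5OC=C)[C@@](C=C)(COCOC)C[C@]3(N(C[Si](C)(C)C)C[C@]4(C)CC(=O)O[C@H]34)[C@H]2O1 | intermediate
32 | aldehyde (cyclopentene with CH2CHO on the allylic ring carbon) | O=C1CC[C@@]2(C5=CCC[C@@H]5CC=O)[C@@](C=C)(COCOC)C[C@]3(N(C[Si](C)(C)C)C[C@]4(C)CC(=O)O[C@H]34)[C@H]2O1 | intermediate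
33 | diene (allyl in place of CH2CHO) | O=C1CC[C@@]2(C5=CCC[C@@H]5CC=C)[C@@](C=C)(COCOC)C[C@]3(N(C[Si](C)(C)C)C[C@]4(C)CC(=O)O[C@H]34)[C@H]2O1 | intermediate
34 | hexacyclic cycloheptene N-(trimethylsilylmethyl) amine | O=C1CC[C@@]2(C5=CCC[C@@H]5CC=C6)[C@@]6(COCOC)C[C@]3(N(C[Si](C)(C)C)C[C@]4(C)CC(=O)O[C@H]34)[C@H]2O1 | intermediate
35 | O-methoxymethyl ether of the target | C[C@@]12CC(=O)O[C@@H]1[C@]13C[C@@]4(COCOC)[C@H](CC[C@H]5CCC=C5[C@]45CCC(=O)O[C@H]15)CN3C2 | intermediate
36 | CNP0247797.1 | C[C@@]12CC(=O)O[C@@H]1[C@]13C[C@@]4(CO)[C@H](CC[C@H]5CCC=C5[C@]45CCC(=O)O[C@H]15)CN3C2 | target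

Total step count: 22. Longest linear sequence: 22 steps (1 to 36).

**Steps most likely to fail**

1. Step 21. The α-amino radical may capture hydrogen before it cyclises (giving the N-methyl amine), back electron transfer may outrun desilylation, or 7-endo closure may compete. Fallback (polar instead of radical C–C formation): from 34, anodic two-electron oxidation (carbon anode, Bu4NCl, MeCN–CH2Cl2, −20 °C) turns the N–CH2SiMe3 group into the N-methyleneiminium ion. This closes onto the cycloheptene in a cationic aza-Prins cyclisation with chloride capture of the secondary cation, giving the chloride F1. Radical dechlorination (Bu3SnH, AIBN, benzene, 80 °C) returns to the route at 35.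

2. Step 14. Formation of the acyl-anion equivalent from the neopentyl α-amino aldehyde may be slow, and facial selectivity in the addition that creates the quaternary carbon may be poor. Fallback (quaternary carbon made by enolate alkylation instead): from 22, N-alkylation with methyl (E)-4-bromobut-2-enoate (K2CO3, MeCN) gives the crotonate amino alcohol F2, and Parikh–Doering oxidation gives the aldehyde F3. An achiral triazolium-catalysed Stetter closure onto the β-monosubstituted acceptor gives the pyrrolidin-3-one F4. Deprotonation at its only enolisable position (KN(SiMe3)2, THF, −78 °C) and methylation with MeI on the less hindered face (syn to the cyclopentane CH2) returns to the route at 26.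

3. Step 7. Conjugate addition at a β-carbon flanked by a quaternary centre may be sluggish, with competing 1,2-addition or electron-transfer cleavage of the α'-acyloxy group. Fallback (cross-electrophile coupling instead of an organometallic donor): from 11, nickel-catalysed reductive conjugate vinylation (vinyl bromide, NiCl2(dme), neocuproine, manganese powder, Et3SiCl, DMF, rt) gives the triethylsilyl enol ether F5. Mild acid hydrolysis returns to the route at 13.

Further compounds
F1 | step 21 | chloride: 35 bearing Cl on the cycloheptane carbon next to the new ring CH (epimer mixture) | C[C@@]12CC(=O)O[C@@H]1[C@]13C[C@@]4(COCOC)[C@H](C(Cl)C[C@H]5CCC=C5[C@]45CCC(=O)O[C@H]15)CN3C2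
F2 | step 14 | crotonate amino alcohol (24 without the alkene methyl group) | O=C1CC[C@@]2(C#C)[C@@](C=C)(COCOC)C[C@@](N(C[Si](C)(C)C)C/C=C/C(=O)OC)(CO)[C@H]2O1
F3 | step 14 | crotonate α-amino aldehyde | O=C1CC[C@@]2(C#C)[C@@](C=C)(COCOC)C[C@@](N(C[Si](C)(C)C)C/C=C/C(=O)OC)(C=O)[C@H]2O1
F4 | step 14 | spiro pyrrolidin-3-one lacking the methyl group (epimers at the CH bearing CH2CO2CH3) | O=C1CC[C@@]2(C#C)[C@@](C=C)(COCOC)C[C@]3(N(C[Si](C)(C)C)CC(CC(=O)OC)C3=O)[C@H]2O1
F5 | step 7 | triethylsilyl enol ether of 13 | O=C1CC[C@@]2(C#C)[C@@](C=C)(COCOC)C=C(O[Si](CC)(CC)CC)[C@H]2O1
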